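**Plan**

- The retrosynthesis first cuts the two O–CH3 bonds on ring C. In each terminal phenol ring (A and D) it then cuts the ring bonds C2–C3 and C4–C5 (phenol numbering: OH on C1, bridge on C3). This leads back to a bis(E-nitroalkene) and two molecules of a 1-methoxy-3-silyloxydiene.
- The enabling feature: rings A and D are 3-alkylphenols with no other substituent, the hydroxyl on C1 and the CH2CH2 bridge on C3. C1, C2, C5 and C6 map onto the diene (oxygen on its C3), and C3–C4 onto a two-carbon dienophile that carries the bridge.
- Each nitroalkene is cut at its C=C bond (Henry reaction, dehydration), each three-carbon arm back to an aryl aldehyde (two-carbon olefination), and the ring B–O–ring C ether bond by SNAr.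
- Forward: the diaryl ether is made first, both arms are grown in parallel, rings A and D are closed at the same time, and demethylation comes last.
- The target has no stereocentre. Alkene geometries and the sp3 centres of the cycloadducts are transient and are erased by hydrogenation or aromatisation.

Key step: step 7

Remark: ring A is the 3-hydroxyphenyl ring bridged to ring B (the 1,4-phenylene ring), ring C is the trioxygenated ring, ring D is the 3-hydroxyphenyl ring bridged to ring C; 3-hydroxy-4,5-dimethoxybenzaldehyde is taken as a purchased compound.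

**Route**

Step 1
Reactants: 1 4-fluorobenzaldehyde; 2 3-hydroxy-4,5-dimethoxybenzaldehyde
Product: 3 3-(4-formylphenoxy)-4,5-dimethoxybenzaldehyde
Conditions: K2CO3, DMF, 130 °C
Reagents that add atoms: none
Why: Nucleophilic aromatic substitution (SNAr), in which the phenoxide of 2 adds para to the formyl group of 1, the formyl group stabilises the anionic σ-adduct and fluoride leaves; neither aldehyde is enolisable, so both should survive carbonate at this temperature.

Step 2
Reactants: 3 3-(4-formylphenoxy)-4,5-dimethoxybenzaldehyde; 4 triethyl phosphonoacetate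
Product: 5 ethyl (E)-3-[4-[5-[(E)-3-ethoxy-3-oxoprop-1-enyl]-2,3-dimethoxyphenoxy]phenyl]prop-2-enoate (bis(E-acrylate))
Conditions: 4 (2.4 equiv), NaH, THF, 0 °C to rt
Reagents that add atoms: triethyl phosphonoacetate (4), CCOC(=O)CP(=O)(OCC)OCC
Why: Double Horner–Wadsworth–Emmons olefination, in which the stabilised phosphonate anion adds to both aryl aldehydes and should give the E-acrylates; the geometry is of no consequence because step 3 saturates both alkenes.

Step 3
Reactants: 5 bis(E-acrylate)
Product: 6 ethyl 3-[4-[5-(3-ethoxy-3-oxopropyl)-2,3-dimethoxyphenoxy]phenyl]propanoate (bis(propanoate))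
Conditions: H2 (1 atm), 10% Pd/C, EtOAc, rt
Reagents that add atoms: none
Why: Heterogeneous catalytic hydrogenation of the two cinnamate C=C bonds; the diaryl ether, the methyl ethers and the esters are inert under these conditions and there is no benzylic C–O bond to hydrogenolyse.

Step 4
Reactants: 6 bis(propanoate)
Product: 7 3-[4-[2,3-dimethoxy-5-(3-oxopropyl)phenoxy]phenyl]propanal (bis(propanal))
Conditions: i-Bu2AlH (2.2 equiv), CH2Cl2, −78 °C; MeOH, then aq. potassium sodium tartrate
Reagents that add atoms: none
Why: Partial reduction of an ester with i-Bu2AlH, in which the tetrahedral aluminium hemiacetal persists at −78 °C and collapses to the aldehyde only on quench, the usual way from ethyl 3-arylpropanoates to 3-arylpropanals.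

Step 5
Reactants: 7 bis(propanal); 8 nitromethane
Product: 9 4-[4-[5-(3-hydroxy-4-nitrobutyl)-2,3-dimethoxyphenoxy]phenyl]-1-nitrobutan-2-ol (bis(nitro alcohol), mixture of diastereomers)
Conditions: MeNO2 (10 equiv), KOt-Bu (0.2 equiv), THF/t-BuOH 1:1, 0 °C to rt
Reagents that add atoms: nitromethane (8), C[N+](=O)[O-]
Why: Henry (nitroaldol) reaction, in which the nitronate of nitromethane adds to both aldehydes while the excess of nitromethane suppresses aldol self-condensation and double addition; the two carbinol centres form without control because step 6 removes them.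

Step 6
Reactants: 9 bis(nitro alcohol)
Product: 11 1,2-dimethoxy-5-[(E)-4-nitrobut-3-enyl]-3-[4-[(E)-4-nitrobut-3-enyl]phenoxy]benzene (bis(E-nitroalkene)), via bis(mesylate) 10 (not isolated)
Conditions: MsCl (2.6 equiv), Et3N (6 equiv), CH2Cl2, −10 to 0 °C
Reagents that add atoms: methanesulfonyl chloride, CS(=O)(=O)Cl (adds the mesyl groups of 10, which are lost again on the way to 11)
Why: Mesylation followed by E1cB elimination, the standard dehydration of a β-nitro alcohol to a conjugated nitroalkene, should give the thermodynamically preferred E isomers; the low temperature limits base-mediated migration of the double bond out of conjugation.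

Step 7
Reactants: 11 bis(E-nitroalkene); 12 (E)-1-methoxy-3-(trimethylsilyloxy)buta-1,3-diene (two molecules are incorporated)
Product: 15 3-[2-[4-[5-[2-(3-hydroxyphenyl)ethyl]-2,3-dimethoxyphenoxy]phenyl]ethyl]phenol (perrottetin F ring C dimethyl ether), via bis(cycloadduct) 13 (not isolated), via bis(nitro enone) 14 (not isolated)
Conditions: 12 (5 equiv), toluene, 80 °C; then 1 M HCl, THF, rt; then DBU (4 equiv), THF, rt to 50 °C, under argon
Reagents that add atoms: (E)-1-methoxy-3-(trimethylsilyloxy)buta-1,3-diene (12), CO/C=C/C(=C)O[Si](C)(C)C
Why: Each nitroalkene is a strongly polarised electron-poor dienophile, and the electron-rich diene should add in a normal-demand, concerted but asynchronous Diels–Alder reaction in which its nucleophilic CH2 terminus (C4) bonds to the arm-bearing β-carbon and its methoxy-bearing C1 to the nitro-bearing carbon. Aqueous acid then hydrolyses the silyl enol ether and eliminates methanol to give the 4-nitro-5-alkylcyclohex-2-enone, and DBU removes nitrous acid across C4–C5 (the nitro group is allylic and its loss is driven by aromatisation), after which the cyclohexa-2,4-dienone tautomerises to the 3-alkylphenol; the closest known reaction type is the Diels–Alder reaction of 1-methoxy-3-silyloxydienes with nitroalkenes used as alkyne equivalents, followed by loss of nitrous acid. Rings A and D each close by an intermolecular (4+2) cycloaddition that forms both new ring bonds (C2–C3 and C4–C5 of the future phenol), not by cyclisation of a tethered chain. The sp3 centres of 13 and 14 form as mixtures and are all erased on aromatisation, so no stereocontrol is needed. The selectivity that counts is regiochemical, hydroxyl meta to the arm, and it is secured by the nitro group as the only polarising substituent of the alkene, which puts diene C4 on the arm-bearing carbon and hence the oxygen-bearing C3 one atom further along; acid is applied before base so that methanol is lost through the ketone and the nitro group stays a leaving group instead of ending in a nitrodiene.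

Step 8
Reactants: 15 perrottetin F ring C dimethyl ether
Product: 16 perrottetin F
Conditions: BBr3 (6 equiv), CH2Cl2, −78 °C to rt; then H2O
Reagents that add atoms: none
Why: Cleavage of aryl methyl ethers with the Lewis acid BBr3 (complexation at oxygen, then bromide attack on the methyl group); the diaryl ether offers no alkyl C–O bond to cleave, and the free phenols only consume reagent as aryl borates that hydrolyse on work-up.

**Compound list**

1 | 4-fluorobenzaldehyde | O=Cc1ccc(F)cc1 | starting material
2 | 3-hydroxy-4,5-dimethoxybenzaldehyde | COc1cc(C=O)cc(O)c1OC | starting material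
3 | 3-(4-formylphenoxy)-4,5-dimethoxybenzaldehyde | O=Cc1ccc(Oc2cc(C=O)cc(OC)c2OC)cc1 | intermediate
4 | triethyl phosphonoacetate | CCOC(=O)CP(=O)(OCC)OCC | starting material
5 | ethyl (E)-3-[4-[5-[(E)-3-ethoxy-3-oxoprop-1-enyl]-2,3-dimethoxyphenoxy]phenyl]prop-2-enoate, bis(E-acrylate) | CCOC(=O)/C=C/c1ccc(Oc2cc(/C=C/C(=O)OCC)cc(OC)c2OC)cc1 | intermediate
6 | ethyl 3-[4-[5-(3-ethoxy-3-oxopropyl)-2,3-dimethoxyphenoxy]phenyl]propanoate, bis(propanoate) | CCOC(=O)CCc1ccc(Oc2cc(CCC(=O)OCC)cc(OC)c2OC)cc1 | intermediate
7 | 3-[4-[2,3-dimethoxy-5-(3-oxopropyl)phenoxy]phenyl]propanal, bis(propanal) | O=CCCc1ccc(Oc2cc(CCC=O)cc(OC)c2OC)cc1 | intermediate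
8 | nitromethane | C[N+](=O)[O-] | starting material
9 | 4-[4-[5-(3-hydroxy-4-nitrobutyl)-2,3-dimethoxyphenoxy]phenyl]-1-nitrobutan-2-ol, bis(nitro alcohol), mixture of diastereomers at the two carbinol centres | O=[N+]([O-])CC(O)CCc1ccc(Oc2cc(CCC(O)C[N+](=O)[O-])cc(OC)c2OC)cc1 | intermediate
10 | bis(mesylate) of 9 (both hydroxyls as methanesulfonates, mixture of diastereomers), formed in the flask and not isolated | CS(=O)(=O)OC(C[N+](=O)[O-])CCc1ccc(Oc2cc(CCC(C[N+](=O)[O-])OS(C)(=O)=O)cc(OC)c2OC)cc1 | intermediate
11 | 1,2-dimethoxy-5-[(E)-4-nitrobut-3-enyl]-3-[4-[(E)-4-nitrobut-3-enyl]phenoxy]benzene, bis(E-nitroalkene) | O=[N+]([O-])/C=C/CCc1ccc(Oc2cc(CC/C=C/[N+](=O)[O-])cc(OC)c2OC)cc1 | intermediate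
12 | (E)-1-methoxy-3-(trimethylsilyloxy)buta-1,3-diene | CO/C=C/C(=C)O[Si](C)(C)C | starting material
13 | bis(cycloadduct): ring B and ring C each carry a 2-[3-methoxy-2-nitro-5-(trimethylsilyloxy)cyclohex-4-en-1-yl]ethyl arm; nitro and arm trans, methoxy centre and the two rings relative to each other as a mixture; not isolated | COC1C=C(O[Si](C)(C)C)CC(CCc2ccc(Oc3cc(CCC4CC(O[Si](C)(C)C)=CC(OC)C4[N+](=O)[O-])cc(OC)c3OC)cc2)C1[N+](=O)[O-] | intermediate
14 | bis(nitro enone): ring B and ring C each carry a 2-(2-nitro-5-oxocyclohex-3-en-1-yl)ethyl arm, that is a 4-nitro-5-alkylcyclohex-2-enone on each arm; mixture of diastereomers; not isolated | O=C1C=CC([N+](=O)[O-])C(CCc2ccc(Oc3cc(CCC4CC(=O)C=CC4[N+](=O)[O-])cc(OC)c3OC)cc2)C1 | intermediate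
15 | 3-[2-[4-[5-[2-(3-hydroxyphenyl)ethyl]-2,3-dimethoxyphenoxy]phenyl]ethyl]phenol, perrottetin F ring C dimethyl ether | Oc1cccc(CCc2ccc(Oc3cc(CCc4cccc(O)c4)cc(OC)c3OC)cc2)c1 | intermediate
16 | perrottetin F, 3-[4-[2-(3-hydroxyphenyl)ethyl]phenoxy]-5-[2-(3-hydroxyphenyl)ethyl]benzene-1,2-diol | Oc1cccc(CCc2ccc(Oc3cc(CCc4cccc(O)c4)cc(O)c3O)cc2)c1 | target

**Step count**

Total steps: 8. Longest linear sequence: 8 steps (1 and 2 to 16).

**Steps most likely to fail**

Step 7. The double cycloaddition may stop after one arm, or the nitroalkene may oligomerise at the temperature the diene needs. The loss of nitrous acid may also be slow, because the proton on C5 of the nitro enone is not acidified by the carbonyl group; DBU would then hold the material as the nitronate, which can oxidise or add to remaining enone. Fallback: setting out from 3, a double Horner–Wadsworth–Emmons reaction with diethyl (3-methoxybenzyl)phosphonate (NaH, THF) should give the bis(E-stilbene) F1. Hydrogenation (H2, 10% Pd/C, EtOAc) would give perrottetin F tetramethyl ether F2, and BBr3 in CH2Cl2 would cleave all four methyl ethers, so that the sequence comes back to the route at 16. Rings A and D are then brought in ready-made instead of being built by cycloaddition.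

Step 6. Triethylamine may move the double bond out of conjugation to the allylic nitro isomer, the nitroalkene may oligomerise under base, or one arm may stop at the mesylate. Fallback: setting out from 7, Wittig methylenation (MePPh3Br, KOt-Bu, THF) should give the bis(but-3-enyl) diaryl ether F3. Radical nitration of both terminal alkenes with AgNO2 and TEMPO (4 Å molecular sieves, 1,2-dichloroethane, 70 °C) would then form the E-nitroalkenes without any amine base and come back to the route at 11.

Step 4. Over-reduction of one or both arms to the alcohol, or incomplete reduction, would leave a mixture of ester, aldehyde and alcohol that is hard to separate. Fallback: setting out from 6, LiAlH4 (THF, 0 °C) would reduce both esters fully to the diol F4, and a Swern oxidation ((COCl)2, DMSO, Et3N, CH2Cl2, −78 °C) would come back to the route at 7.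

**Further compounds**

F1 | step 7 | 1,2-dimethoxy-5-[(E)-2-(3-methoxyphenyl)ethenyl]-3-[4-[(E)-2-(3-methoxyphenyl)ethenyl]phenoxy]benzene, bis(E-stilbene) | COc1cccc(/C=C/c2ccc(Oc3cc(/C=C/c4cccc(OC)c4)cc(OC)c3OC)cc2)c1
F2 | step 7 | perrottetin F tetramethyl ether | COc1cccc(CCc2ccc(Oc3cc(CCc4cccc(OC)c4)cc(OC)c3OC)cc2)c1
F3 | step 6 | 5-(but-3-enyl)-3-[4-(but-3-enyl)phenoxy]-1,2-dimethoxybenzene, bis(but-3-enyl) diaryl ether | C=CCCc1ccc(Oc2cc(CCC=C)cc(OC)c2OC)cc1
F4 | step 4 | 3-[4-[5-(3-hydroxypropyl)-2,3-dimethoxyphenoxy]phenyl]propan-1-ol, diol | OCCCc1ccc(Oc2cc(CCCO)cc(OC)c2OC)cc1
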